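The readings are calculated from invented constants.

I followed one molecule.

in all of them: starting material 45 mM (fed, over 2.0 min)

| charge | reagent | free catalyst | added ligand | temperature | remark | time |
|---|---|---|---|---|---|---|
| teal | 1.8 equiv | 0.05 mol% | 23 µM | −20 °C | run made earlier; the fed solution adds 0.50 times the starting volume |  |
| violet | 1.2 equiv | 0.05 mol% | 46 µM | −20 °C | run made earlier; the fed solution adds 0.50 times the starting volume |  |
| winter | 1.20 equiv | 0.025 mol% | 23 µM |  | at 5 °C throughout; the fed solution adds 0.50 times the starting volume | 8.0 min |
| dusk | 1.20 equiv | 0.05 mol% | 23 µM |  | at −20 °C until 2.0 min, from then on at 5 °C; the fed solution adds 0.50 times the starting volume | 8.0 min |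

| run | time / min | target / % |
|---|---|---|
| teal | 0.667 | 1.4 |
| teal | 1.33 | 1.3 |
| teal | 2.00 | 2.2 |
| teal | 3.00 | 3.0 |
| teal | 4.00 | 5.3 |
| teal | 5.00 | 7.2 |
| violet | 0.417 | 0 |
| violet | 0.667 | 0.2 |
| violet | 0.833 | 0.6 |
| violet | 1.33 | 1.3 |
| violet | 2.00 | 2.0 |
| violet | 3.00 | 3.9 |
| violet | 5.00 | 8.4 |

(standard deviation of a reading: 0.5 percentage points)

- every charge counts on the volume at the start, and the solution that is fed holds the whole dose
- the earlier runs do not show what temperature does; that part of a forecast is a guess
- percentages count the whole charge, also what has not yet gone in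
- no earlier run changes the charge of free catalyst; that part of a forecast is a guess

* the winner by amount of target, in percent of the starting material charged; "neither" if no more than 2 percentage points parts them (winter / dusk / neither)
* how much target is there at the end, in percent of the starting material charged: winter
* how much target is there at the end, in percent of the starting material charged: dusk

Once in the flask, a molecule of starting material has some chance per minute of becoming target, a pseudo-first-order constant, and after the feed the slope of the target curve reads that chance. From the end of the feed to the last reading, teal gave 0.0167 min⁻¹ and its neighbour violet gave 0.0213 min⁻¹. Teal had 1.50 times the reagent of violet, and violet had twice the added ligand of teal. Still, the slopes differ by 0.00460 min⁻¹ against a scatter of 0.00333 min⁻¹ on such a difference, though the two changes could have offset each other. Teal and violet held the same catalyst after the feed, 15.0 µM counting all its forms. Dividing the mean chance, 0.0190 min⁻¹, by this catalyst gave the chance per minute per unit of catalyst, E, the specificity constant kcat/KM: 1270 L mol⁻¹ min⁻¹ at −20 °C.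

No earlier run shows warming or a change of catalyst, so I guessed that E rises 4-fold at 5 °C and that the chance follows the catalyst in proportion. Dusk starts its warm minutes with 2.10% of target, as read from the runs, and has 6.00 min at 15.0 µM. That gave me 37.9%. Winter has half the catalyst, 7.50 µM, and its average molecule, fed in mid-feed, has 7.00 min. That gave me 23.4%, so dusk came out ahead of winter.

The forecast said dusk, with 41% for winter and 60% for dusk, because “Halving the catalyst costs more than the early cold period”, and both its numbers stood higher than mine.

The simulation gave 17.8% for winter and 28.5% for dusk, so dusk won by 11 percentage points.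

    reagent + free catalyst ⇌ catalyst intermediate A (K = 42.0 L mol⁻¹, k = 67000 L mol⁻¹ min⁻¹, Ea = 36.0 kJ mol⁻¹, ΔH = −90.0 kJ mol⁻¹)
    catalyst intermediate A → catalyst intermediate B (k = 1600 min⁻¹, Ea = 44.0 kJ mol⁻¹)
    starting material + catalyst intermediate B ⇌ catalyst intermediate C (K = 14.0 L mol⁻¹, k = 2000 L mol⁻¹ min⁻¹, Ea = 37.0 kJ mol⁻¹, ΔH = −16.0 kJ mol⁻¹)
    catalyst intermediate C ⇌ free catalyst + target (K = 0.330 M, k = 320 min⁻¹, Ea = 53.0 kJ mol⁻¹, ΔH = −18.0 kJ mol⁻¹)
    free catalyst + added ligand ⇌ idle complex (K = 31000 L mol⁻¹, k = 32000 L mol⁻¹ min⁻¹, Ea = 35.0 kJ mol⁻¹, ΔH = −16.0 kJ mol⁻¹)
    (constants at −20 °C)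

In dusk, catalyst intermediate B held 83.5% of the catalyst at the change of temperature and 60.4% at the end, while free catalyst went from 2.86% to 28.6%. Starting material in dusk fell from 98.0% to 71.5% over the warm minutes, which puts E at 3500 L mol⁻¹ min⁻¹, or 2.76 times the cold value. A flask like winter but with 76 mM of starting material holds 12.7 µM of catalyst, so this E reckons it at 26.6%, and that flask gave 27.2%.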